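The route hinges on removing the ether oxygen from the tetrahydrofuran ring (O, C1', C2', C5, C6). C6 then bonds to C1', and the cyclobutanone C5–C6–C1'–C2' fused to the bicyclo[2.2.2]octenone (bridgeheads C5 and C8) is the [2+2] adduct of a ketene C2'=C1'=O, tethered to C8 through C3', with the C5=C6 silyl enol ether of a dearomatised flavanone. One operation forms C1'–C6 and C2'–C5, both carbocycles and the C2', C5 and C6 stereocentres, all relayed from C8. The precursor is the (2R,8R) acid chloride whose quaternary C8 carries methyl and the CMe2CH2COCl arm; oxygen is inserted afterwards between C1' and C6 with retention.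

Key step: step 10

Remark on numbering: flavanone locants are used throughout (O1, C2, C3, C4, C4a, C5 to C8, C8a; ring A carbocycle, ring C pyranone), and the five-carbon bridge is C1' (OCH2), C2' (CH), C3' (CMe2).

Remark on configuration: the target is 2R,5R,6S,8R,2'R. The cyclobutanone 20 has the same spatial arrangement but reads 2R,5R,6R,8R,2'S, because the CIP priorities at C6 and C2' change.

Remark on design:
- C8 is made quaternary by a sigmatropic shift onto a ring carbon that already bears methyl. Methylating a C8 that already carries the tertiary arm would be expected to go to the less hindered C6 instead.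
- The silyl group is put on O5 while ring A is still aromatic, so the enol ether regiochemistry (O5, not O7) is never in question.
- The acyl chloride is made without HCl, to spare the vinylogous silyl ester.

Assumption: C2 is too remote to control C8 in step 6, so both C8 epimers should form. They are taken to be separable by chromatography, and only the 8R series is carried on.

Step 1
Reactants: 1 2',4',6'-trihydroxyacetophenone; 2 iodomethane
Product: 4 1-(2,4,6-trihydroxy-3,5-dimethylphenyl)ethan-1-one, via monomethyl ketone 3 (not isolated)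
Conditions: NaOMe (2.2 equiv), MeI (2.2 equiv), MeOH, 0 °C to rt
Reagents that add atoms: iodomethane, CI
Why: Base-mediated C-methylation of the phloroglucinol nucleus (enolate alkylation in a protic solvent) should take place at the two free ring carbons, and limiting the reagent to two equivalents should hold back geminal dimethylation.

Step 2
Reactants: 4 1-(2,4,6-trihydroxy-3,5-dimethylphenyl)ethan-1-one; 5 N,N-dimethylformamide dimethyl acetal
Product: 7 5,7-dihydroxy-6,8-dimethyl-4H-chromen-4-one, via enaminone 6 (not isolated)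
Conditions: Me2NCH(OMe)2 (1.5 equiv), THF, 65 °C; then conc. HCl, EtOH, 70 °C
Reagents that add atoms: N,N-dimethylformamide dimethyl acetal, COC(OC)N(C)C
Why: Enaminone formation at the acetyl methyl group followed by acid-promoted addition–elimination of an ortho phenol (enaminone route to chromones) should close ring C, and because the two ortho hydroxyls are equivalent only one chromone can form.

Step 3
Reactants: 7 5,7-dihydroxy-6,8-dimethyl-4H-chromen-4-one; 8 phenylboronic acid
Product: 9 (2R)-5,7-dihydroxy-6,8-dimethyl-2-phenyl-2,3-dihydro-4H-chromen-4-one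
Conditions: PhB(OH)2 (2 equiv), Pd(OCOCF3)2 (5 mol%), (S)-4-tert-butyl-2-(pyridin-2-yl)-4,5-dihydrooxazole (6 mol%), NH4PF6 (30 mol%), H2O (5 equiv), ClCH2CH2Cl, 60 °C
Reagents that add atoms: phenylboronic acid, OB(O)c1ccccc1
Why: Palladium-catalysed asymmetric conjugate addition of an arylboronic acid to the chromone enone sets C2, the pyridine-oxazoline ligand shielding one face of C2=C3 so that phenyl should be delivered to give 2R (the ligand antipode is used if the sense proves opposite).

Step 4
Reactants: 9 (2R)-5,7-dihydroxy-6,8-dimethyl-2-phenyl-2,3-dihydro-4H-chromen-4-one; 10 3-methylbut-2-en-1-ol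
Product: 11 (2R)-5-hydroxy-6,8-dimethyl-7-[(3-methylbut-2-en-1-yl)oxy]-2-phenyl-2,3-dihydro-4H-chromen-4-one
Conditions: PPh3, i-PrO2CN=NCO2i-Pr, THF, 0 °C to rt
Reagents that add atoms: 3-methylbut-2-en-1-ol, CC(C)=CCO
Why: Mitsunobu etherification should alkylate only the acidic, non-chelated 7-hydroxyl under neutral conditions, which avoids base-induced opening of ring C and loss of the C2 configuration.

Step 5
Reactants: 11 (2R)-5-hydroxy-6,8-dimethyl-7-[(3-methylbut-2-en-1-yl)oxy]-2-phenyl-2,3-dihydro-4H-chromen-4-one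
Product: 12 (2R)-5-{[tert-butyl(dimethyl)silyl]oxy}-6,8-dimethyl-7-[(3-methylbut-2-en-1-yl)oxy]-2-phenyl-2,3-dihydro-4H-chromen-4-one
Conditions: TBSOTf (1.5 equiv), 2,6-lutidine (2.5 equiv), CH2Cl2, 0 °C to rt
Reagents that add atoms: tert-butyldimethylsilyl trifluoromethanesulfonate, CC(C)(C)[Si](C)(C)OS(=O)(=O)C(F)(F)F
Why: Silylation of the hydrogen-bonded 5-hydroxyl with the silyl triflate is done on the aromatic ring, where O5 is unambiguous, so that this group becomes the C5 silyl enol ether in step 6.

Step 6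
Reactants: 12 (2R)-5-{[tert-butyl(dimethyl)silyl]oxy}-6,8-dimethyl-7-[(3-methylbut-2-en-1-yl)oxy]-2-phenyl-2,3-dihydro-4H-chromen-4-one
Product: 13 (2R,8R)-5-{[tert-butyl(dimethyl)silyl]oxy}-6,8-dimethyl-8-(2-methylbut-3-en-2-yl)-2-phenyl-2,3-dihydro-4H-chromene-4,7(8H)-dione
Conditions: degassed PhMe (0.05 M), 2,6-di-tert-butyl-4-methylpyridine (0.2 equiv), 150 °C, sealed tube; chromatographic separation of the C8 epimers; used promptly
Reagents that add atoms: none
Why: In this dearomative aromatic Claisen rearrangement both ortho positions are methylated, so the [3,3] shift from O7 should stop at a cyclohexadienone; C8 is preferred over C6 because the coplanar O1 (not the twisted O5 silyl ether) puts double-bond character into C7–C8 and C6 is flanked by the bulky silyloxy group, the O5 silyl group rules out onward Cope migration to C6, and since C2 gives no useful induction at C8 the 8R epimer is obtained by separation from its 8S partner.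

Step 7
Reactants: 13 (2R,8R)-5-{[tert-butyl(dimethyl)silyl]oxy}-6,8-dimethyl-8-(2-methylbut-3-en-2-yl)-2-phenyl-2,3-dihydro-4H-chromene-4,7(8H)-dione
Product: 15 (2R,8R)-5-{[tert-butyl(dimethyl)silyl]oxy}-8-(4-hydroxy-2-methylbutan-2-yl)-6,8-dimethyl-2-phenyl-2,3-dihydro-4H-chromene-4,7(8H)-dione, via alkylborane 14 (not isolated)
Conditions: 9-BBN (2 equiv), THF, 0 °C to rt; then 30% H2O2, pH 7 phosphate buffer, MeOH, 0 °C
Reagents that add atoms: hydrogen peroxide, OO
Why: In this anti-Markovnikov hydroboration–oxidation the bulky borane should add only to the monosubstituted vinyl group (the ring alkenes are tetrasubstituted and both carbonyls are deactivated vinylogous esters), and buffered peroxide should spare the silyl enol ether.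

Step 8
Reactants: 15 (2R,8R)-5-{[tert-butyl(dimethyl)silyl]oxy}-8-(4-hydroxy-2-methylbutan-2-yl)-6,8-dimethyl-2-phenyl-2,3-dihydro-4H-chromene-4,7(8H)-dione
Product: 17 3-[(2R,8R)-5-{[tert-butyl(dimethyl)silyl]oxy}-6,8-dimethyl-4,7-dioxo-2-phenyl-3,4,7,8-tetrahydro-2H-chromen-8-yl]-3-methylbutanoic acid, via aldehyde 16 (not isolated)
Conditions: (n-Pr4N)RuO4 (10 mol%), N-methylmorpholine N-oxide monohydrate (10 equiv), MeCN, rt
Reagents that add atoms: water, O
Why: Perruthenate-catalysed oxidation in the presence of amine-oxide hydrate should take the primary alcohol through the aldehyde hydrate to the acid at near-neutral pH, which is chosen for the hydrolytically sensitive vinylogous silyl ester.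

Step 9
Reactants: 17 3-[(2R,8R)-5-{[tert-butyl(dimethyl)silyl]oxy}-6,8-dimethyl-4,7-dioxo-2-phenyl-3,4,7,8-tetrahydro-2H-chromen-8-yl]-3-methylbutanoic acid
Product: 18 3-[(2R,8R)-5-{[tert-butyl(dimethyl)silyl]oxy}-6,8-dimethyl-4,7-dioxo-2-phenyl-3,4,7,8-tetrahydro-2H-chromen-8-yl]-3-methylbutanoyl chloride
Conditions: 1-chloro-N,N,2-trimethylprop-1-en-1-amine (1.3 equiv), CH2Cl2, 0 °C to rt; evaporated and used crude
Reagents that add atoms: 1-chloro-N,N,2-trimethylprop-1-en-1-amine, CC(C)=C(Cl)N(C)C
Why: The α-chloroenamine should convert the acid into its chloride without releasing HCl (neutral acyl chloride formation), so the C5 silyl enol ether survives, and C7 has no α-hydrogen and therefore cannot form an enol lactone with the arm.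

Step 10
Reactants: 18 3-[(2R,8R)-5-{[tert-butyl(dimethyl)silyl]oxy}-6,8-dimethyl-4,7-dioxo-2-phenyl-3,4,7,8-tetrahydro-2H-chromen-8-yl]-3-methylbutanoyl chloride
Product: 20 (2R,5R,6R,8R,2'S)-5-O-TBS cage cyclobutanone, via ketene 19 (not isolated)
Conditions: Et3N (2 equiv), PhMe, 80 °C, slow addition of 18 to a final 0.005 M
Reagents that add atoms: none
Why: Et3N dehydrochlorinates 18 to the ketene 19; its electrophilic carbonyl carbon C1' attacks C6, the nucleophilic β-carbon of the C5 silyl enol ether, positive charge develops at C5 (stabilised by the silyloxy group and by the O1–C8a=C4a unit) and C2' closes onto it, an asynchronous thermal [2+2]. The closest known reaction type is the intramolecular ketene–alkene cycloaddition of ketenes made from acid chlorides and a tertiary amine, including its enol ether variants. The six-membered carbocycle C8–C3'–C2'–C5–C4a–C8a closes through C2'–C5 by bridging the 1,4-positions of the cyclohexadienone (boat-like, giving the bicyclo[2.2.2]octenone), and the four-membered ring C5–C6–C1'–C2' closes through C1'–C6 in the crossed, bridged orientation that the enol ether polarisation dictates. C2', C5 and C6 are all controlled by C8, because the two-atom tether can reach C5=C6 only on the ring face that carries it and the ketene adds suprafacially to that face. The step needs site selectivity for C5=C6 over C4a=C8a and over dimerisation or acylation at oxygen: C4a=C8a is electron-poor and out of reach, C7 has no α-hydrogen and so offers no enol oxygen, and high dilution suppresses intermolecular reaction.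

Step 11
Reactants: 20 (2R,5R,6R,8R,2'S)-5-O-TBS cage cyclobutanone
Product: 22 (2R,5R,6S,8R,2'S)-5-O-TBS cage methyl acetal (both C1' epimers), via oxacarbene 21 (not isolated)
Conditions: hν (300–350 nm, borosilicate filter), degassed MeOH–CH2Cl2 (1:1), 0 °C
Reagents that add atoms: methanol, CO
Why: In this photochemical ring expansion of a cyclobutanone, α-cleavage should occur at C1'–C6 (giving the tertiary radical stabilised by the C7 carbonyl), the acyl radical recloses on oxygen to a 2-oxacyclopentylidene that inserts into the O–H bond of methanol, and C6 keeps its configuration because the oxygen arrives on the face the carbon left.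

Step 12
Reactants: 22 (2R,5R,6S,8R,2'S)-5-O-TBS cage methyl acetal
Product: 23 (2R,5R,6S,8R,2'R)-5-O-TBS ether of the target
Conditions: Et3SiH (5 equiv), BF3·OEt2 (2 equiv), CH2Cl2, −78 to −30 °C
Reagents that add atoms: none
Why: In this ionic hydrogenation of a cyclic acetal, BF3 ionises the exocyclic methoxy group to the ring oxocarbenium ion, which triethylsilane should reduce at C1' without touching the hindered ketones or the tertiary silyl ether, and C1' ceases to be a stereocentre.

Step 13
Reactants: 23 (2R,5R,6S,8R,2'R)-5-O-TBS ether of the target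
Product: 24 CNP0322161.2
Conditions: HF·pyridine, THF–pyridine, 0 °C to rt, polypropylene vessel
Reagents that add atoms: none
Why: Fluoride-mediated desilylation under acidic conditions should free the bridgehead tertiary alcohol while avoiding the alkoxide that could start retro-aldol cleavage of C5–C6.

Compound list
1 | 1-(2,4,6-trihydroxyphenyl)ethan-1-one (2',4',6'-trihydroxyacetophenone) | CC(=O)c1c(O)cc(O)cc1O | starting material
2 | iodomethane | CI | starting material
3 | 1-(2,4,6-trihydroxy-3-methylphenyl)ethan-1-one | CC(=O)c1c(O)cc(O)c(C)c1O | intermediate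
4 | 1-(2,4,6-trihydroxy-3,5-dimethylphenyl)ethan-1-one | CC(=O)c1c(O)c(C)c(O)c(C)c1O | intermediate
5 | N,N-dimethylformamide dimethyl acetal | COC(OC)N(C)C | starting material
6 | (E)-3-(dimethylamino)-1-(2,4,6-trihydroxy-3,5-dimethylphenyl)prop-2-en-1-one | CN(C)/C=C/C(=O)c1c(O)c(C)c(O)c(C)c1O | intermediate
7 | 5,7-dihydroxy-6,8-dimethyl-4H-chromen-4-one | Cc1c(O)c(C)c2occc(=O)c2c1O | intermediate
8 | phenylboronic acid | OB(O)c1ccccc1 | starting material
9 | (2R)-5,7-dihydroxy-6,8-dimethyl-2-phenyl-2,3-dihydro-4H-chromen-4-one | O=C1C[C@H](c2ccccc2)Oc2c(C)c(O)c(C)c(O)c12 | intermediate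
10 | 3-methylbut-2-en-1-ol | CC(C)=CCO | starting material
11 | (2R)-5-hydroxy-6,8-dimethyl-7-[(3-methylbut-2-en-1-yl)oxy]-2-phenyl-2,3-dihydro-4H-chromen-4-one | O=C1C[C@H](c2ccccc2)Oc2c(C)c(OCC=C(C)C)c(C)c(O)c12 | intermediate
12 | (2R)-5-{[tert-butyl(dimethyl)silyl]oxy}-6,8-dimethyl-7-[(3-methylbut-2-en-1-yl)oxy]-2-phenyl-2,3-dihydro-4H-chromen-4-one | O=C1C[C@H](c2ccccc2)Oc2c(C)c(OCC=C(C)C)c(C)c(O[Si](C)(C)C(C)(C)C)c12 | intermediate
13 | (2R,8R)-5-{[tert-butyl(dimethyl)silyl]oxy}-6,8-dimethyl-8-(2-methylbut-3-en-2-yl)-2-phenyl-2,3-dihydro-4H-chromene-4,7(8H)-dione | C=CC(C)(C)[C@@]1(C)C(=O)C(C)=C(O[Si](C)(C)C(C)(C)C)C2=C1O[C@@H](c1ccccc1)CC2=O | intermediate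
14 | B-alkyl-9-borabicyclo[3.3.1]nonane from 13, boron on the terminal carbon C1' (2R,8R) | C(CC(C)(C)[C@@]1(C)C(=O)C(C)=C(O[Si](C)(C)C(C)(C)C)C2=C1O[C@@H](c1ccccc1)CC2=O)B1C2CCCC1CCC2 | intermediate
15 | (2R,8R)-5-{[tert-butyl(dimethyl)silyl]oxy}-8-(4-hydroxy-2-methylbutan-2-yl)-6,8-dimethyl-2-phenyl-2,3-dihydro-4H-chromene-4,7(8H)-dione | OCCC(C)(C)[C@@]1(C)C(=O)C(C)=C(O[Si](C)(C)C(C)(C)C)C2=C1O[C@@H](c1ccccc1)CC2=O | intermediate
16 | 3-[(2R,8R)-5-{[tert-butyl(dimethyl)silyl]oxy}-6,8-dimethyl-4,7-dioxo-2-phenyl-3,4,7,8-tetrahydro-2H-chromen-8-yl]-3-methylbutanal | O=CCC(C)(C)[C@@]1(C)C(=O)C(C)=C(O[Si](C)(C)C(C)(C)C)C2=C1O[C@@H](c1ccccc1)CC2=O | intermediate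
17 | 3-[(2R,8R)-5-{[tert-butyl(dimethyl)silyl]oxy}-6,8-dimethyl-4,7-dioxo-2-phenyl-3,4,7,8-tetrahydro-2H-chromen-8-yl]-3-methylbutanoic acid | OC(=O)CC(C)(C)[C@@]1(C)C(=O)C(C)=C(O[Si](C)(C)C(C)(C)C)C2=C1O[C@@H](c1ccccc1)CC2=O | intermediate
18 | 3-[(2R,8R)-5-{[tert-butyl(dimethyl)silyl]oxy}-6,8-dimethyl-4,7-dioxo-2-phenyl-3,4,7,8-tetrahydro-2H-chromen-8-yl]-3-methylbutanoyl chloride (precursor of the key step) | O=C(Cl)CC(C)(C)[C@@]1(C)C(=O)C(C)=C(O[Si](C)(C)C(C)(C)C)C2=C1O[C@@H](c1ccccc1)CC2=O | intermediate
19 | ketene 3-[(2R,8R)-5-{[tert-butyl(dimethyl)silyl]oxy}-6,8-dimethyl-4,7-dioxo-2-phenyl-3,4,7,8-tetrahydro-2H-chromen-8-yl]-3-methylbut-1-en-1-one | O=C=CC(C)(C)[C@@]1(C)C(=O)C(C)=C(O[Si](C)(C)C(C)(C)C)C2=C1O[C@@H](c1ccccc1)CC2=O | intermediate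
20 | (2R,5R,6R,8R,2'S)-cage cyclobutanone (product of the key step): bicyclo[2.2.2]octene with bridgeheads C5 (OTBS) and C8 (Me), bridges C6(Me)–C7(=O), C4a=C8a and C2'H–C3'Me2, carbonyl C1' joining C2' to C6, ring C (O1–C2HPh–C3H2–C4=O) fused at C4a=C8a | CC1(C)[C@@H]2C(=O)[C@]3(C)C(=O)[C@@]1(C)C1=C(C(=O)C[C@H](c4ccccc4)O1)[C@]23O[Si](C)(C)C(C)(C)C | intermediate
21 | oxacarbene from 20: C6 bonded to the former carbonyl oxygen, divalent C1' between that oxygen and C2' | CC1(C)[C@@H]2[C]O[C@]3(C)C(=O)[C@@]1(C)C1=C(C(=O)C[C@H](c4ccccc4)O1)[C@]23O[Si](C)(C)C(C)(C)C | intermediate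
22 | (2R,5R,6S,8R,2'S)-cage methyl acetal: as 23 with OMe on C1' (both C1' epimers) | CC1(C)[C@@H]2C(OC)O[C@]3(C)C(=O)[C@@]1(C)C1=C(C(=O)C[C@H](c4ccccc4)O1)[C@]23O[Si](C)(C)C(C)(C)C | intermediate
23 | (2R,5R,6S,8R,2'R)-5-O-tert-butyldimethylsilyl ether of the target | CC1(C)[C@@H]2CO[C@]3(C)C(=O)[C@@]1(C)C1=C(C(=O)C[C@H](c4ccccc4)O1)[C@]23O[Si](C)(C)C(C)(C)C | intermediate
24 | CNP0322161.2, (2R,5R,6S,8R,2'R) | CC1(C)[C@@H]2CO[C@]3(C)C(=O)[C@@]1(C)C1=C(C(=O)C[C@H](c4ccccc4)O1)[C@]23O | target

Total step count: 13. Longest linear sequence: 13 steps (1 to 24).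

Steps most likely to fail

Step 10. The ketene may dimerise or fail to engage C5=C6, which is a push–pull alkene weakened by conjugation to C7=O. The amine may also open ring C by β-elimination of O1 from C2, which would scramble C2. The fallback sets out from acid 17 and uses the more electrophilic, non-dimerising keteniminium ion in place of the ketene. Activation of 17 with 1-chloro-N,N,2-trimethylprop-1-en-1-amine and addition of pyrrolidine should give the pyrrolidine amide F1. Tf2O with 2,4,6-collidine in ClCH2CH2Cl at 80 °C should convert F1 into the keteniminium salt, which closes on C5=C6 in the same orientation to the cyclobutaniminium triflate F2. Hydrolysis of F2 with aqueous NaHCO3 returns to the route at 20.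

Step 6. The rearrangement may stall at the aryl ether for lack of driving force. The new allyl group may move on by a Cope shift to C4a or migrate to C6. There is also no facial control at C8, so half of the material is the wrong epimer at best. The fallback sets out from chromone 7 and runs the shift before C2 exists. Prenyl bromide with K2CO3 in acetone should give 5-hydroxy-6,8-dimethyl-7-(3-methylbut-2-enyloxy)chromone F3, and TBSOTf with 2,6-lutidine its 5-silyl ether F4. Heating F4 should give the racemic 8-(2-methylbut-3-en-2-yl) dienone F5, because only migration to C8 leaves a complete 4-pyranone ring, which offsets the lost benzenoid ring and disfavours C6 and C4a. Phenyl is then added to C2 of F5 with PhB(OH)2, Pd(OCOCF3)2 and the pyridine-oxazoline ligand as in step 3, so that the catalyst fixes C2 as R. Separation of the 8R diastereomer rejoins the route at 13.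

Step 11. Light may be absorbed mainly by the vinylogous ester chromophore. The β,γ-unsaturated C7 ketone may undergo a 1,3-acyl shift, or methanol may cleave the strained 1,3-diketone in the dark. The fallback sets out from 20 and inserts the oxygen thermally. Baeyer–Villiger oxidation with mCPBA and NaHCO3 in CH2Cl2 at 0 °C should attack only the strained cyclobutanone. The fully substituted C6 is expected to migrate with retention, giving the γ-lactone F6, although this regiochemistry would have to be confirmed. Reduction of F6 with i-Bu2AlH at −78 °C should give the lactol F7. Treating F7 with Et3SiH and BF3·OEt2 as in step 12 comes back to the route at 23.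

Further compounds
F1 | step 10 | pyrrolidine amide of acid 17 (2R,8R) | O=C(N1CCCC1)CC(C)(C)[C@@]1(C)C(=O)C(C)=C(O[Si](C)(C)C(C)(C)C)C2=C1O[C@@H](c1ccccc1)CC2=O
F2 | step 10 | cyclobutaniminium triflate (20 with C1'=N+ pyrrolidinium in place of C1'=O) | CC1(C)[C@@H]2C(=[N+]4CCCC4)[C@]3(C)C(=O)[C@@]1(C)C1=C(C(=O)C[C@H](c4ccccc4)O1)[C@]23O[Si](C)(C)C(C)(C)C.[O-]S(=O)(=O)C(F)(F)F
F3 | step 6 | 5-hydroxy-6,8-dimethyl-7-[(3-methylbut-2-en-1-yl)oxy]-4H-chromen-4-one | Cc1c(OCC=C(C)C)c(C)c2occc(=O)c2c1O
F4 | step 6 | 5-{[tert-butyl(dimethyl)silyl]oxy}-6,8-dimethyl-7-[(3-methylbut-2-en-1-yl)oxy]-4H-chromen-4-one | Cc1c(OCC=C(C)C)c(C)c2occc(=O)c2c1O[Si](C)(C)C(C)(C)C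
F5 | step 6 | racemic 5-{[tert-butyl(dimethyl)silyl]oxy}-6,8-dimethyl-8-(2-methylbut-3-en-2-yl)-4H-chromene-4,7(8H)-dione | C=CC(C)(C)C1(C)C(=O)C(C)=C(O[Si](C)(C)C(C)(C)C)C2=C1OC=CC2=O
F6 | step 11 | cage γ-lactone (23 with C1'=O in place of C1'H2) | CC1(C)[C@@H]2C(=O)O[C@]3(C)C(=O)[C@@]1(C)C1=C(C(=O)C[C@H](c4ccccc4)O1)[C@]23O[Si](C)(C)C(C)(C)C
F7 | step 11 | cage lactol (23 with OH on C1', both epimers) | CC1(C)[C@@H]2C(O)O[C@]3(C)C(=O)[C@@]1(C)C1=C(C(=O)C[C@H](c4ccccc4)O1)[C@]23O[Si](C)(C)C(C)(C)C
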